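**Strategy**

- Cuts: the two O–S bonds and the three O–benzyl bonds go first. C3–O3 and C4'–O4' are then cut in one move, back to a 4'-borylflavone. Behind that lie C4'–B (from C4'–Br), the O1–C2 bond of ring C, and the C2–C3 bond that joins a ring A acetophenone to a ring B aldehyde.
- Enabling feature: O1 of ring C pushes electron density through C2=C3 toward the C4 carbonyl, so C3 behaves as an enol-ether carbon that accepts electrophilic oxygen. C4' of ring B can hold a boryl group that the same oxidant turns into C–O. O3 and O4', the two sulfated oxygens, therefore arrive together and late, while O5, O7 and O3' are benzyl ethers from the start.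
- Forward order: rings A and B are bought as arenes and joined by a Claisen–Schmidt condensation. Ring C is closed by oxidative cyclisation of the chalcone, bromine is exchanged for boron, the twin oxygenation follows, then bis-sulfation and hydrogenolysis.
- Stereochemistry: the target has no stereocentre. The E alkene of the chalcone and the racemic cis-fused 2,3-epoxide of the key step are both transient.

Key step: step 6

Remark: the sulfate monoesters are drawn as free hydrogen sulfates throughout, although the benzylated bissulfate is handled as its dipotassium salt and the free acid of the target is released only at the end by cold cation exchange. Racemic compounds with two stereocentres are drawn as one enantiomer.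

**Route**

Step 1
Reactants: 1 2',4',6'-trihydroxyacetophenone
Product: 2 2'-hydroxy-4',6'-bis(benzyloxy)acetophenone
Conditions: BnBr (2.1 equiv), K2CO3 (2.2 equiv), DMF, 0 °C to rt
Reagents that add atoms: benzyl bromide BrCc1ccccc1
Why: Williamson etherification should stop at the 4',6'-dibenzyl ether, because the 4'-OH and one ortho-OH alkylate readily whereas the last ortho-OH is held in a hydrogen bond to the acetyl carbonyl and is too weakly nucleophilic for a slight excess of BnBr at room temperature.

Step 2
Reactants: 3 4-bromo-3-hydroxybenzaldehyde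
Product: 4 3-(benzyloxy)-4-bromobenzaldehyde
Conditions: BnBr (1.1 equiv), K2CO3, DMF, rt
Reagents that add atoms: benzyl bromide BrCc1ccccc1
Why: Williamson etherification of the only phenol, with the aldehyde and the aryl bromide inert to K2CO3 and BnBr.

Step 3
Reactants: 2 2'-hydroxy-4',6'-bis(benzyloxy)acetophenone; 4 3-(benzyloxy)-4-bromobenzaldehyde
Product: 5 (E)-1-[2,4-bis(benzyloxy)-6-hydroxyphenyl]-3-[3-(benzyloxy)-4-bromophenyl]prop-2-en-1-one
Conditions: KOH (50% aq.), EtOH/THF, rt
Reagents that add atoms: none
Why: Claisen–Schmidt (crossed aldol) condensation of the methyl ketone enolate with a non-enolisable aldehyde, in which E1cB dehydration should give the conjugated E alkene under thermodynamic control while the aryl bromide and benzyl ethers tolerate hydroxide at room temperature.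

Step 4
Reactants: 5 (E)-1-[2,4-bis(benzyloxy)-6-hydroxyphenyl]-3-[3-(benzyloxy)-4-bromophenyl]prop-2-en-1-one
Product: 6 5,7,3'-tris(benzyloxy)-4'-bromoflavone
Conditions: iodine (I2, 10 mol %), DMSO, 120 °C, stopped at full conversion
Reagents that add atoms: none
Why: Iodine-catalysed oxidative cyclisation of a 2'-hydroxychalcone in DMSO (6-endo oxa-Michael closure of ring C, alpha-iodination and loss of HI, with DMSO returning HI to I2) is a standard entry to flavones, and a brief heating period should limit HI-induced cleavage of the 5-O-benzyl ether next to the carbonyl.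

Step 5
Reactants: 6 5,7,3'-tris(benzyloxy)-4'-bromoflavone; 7 bis(pinacolato)diboron
Product: 8 5,7,3'-tris(benzyloxy)-4'-(4,4,5,5-tetramethyl-1,3,2-dioxaborolan-2-yl)flavone
Conditions: Pd(dppf)Cl2 (5 mol %), KOAc (3 equiv), 1,4-dioxane, 90 °C
Reagents that add atoms: none
Why: Miyaura borylation, in which oxidative addition of the aryl bromide to zerovalent palladium formed from Pd(dppf)Cl2, acetate-assisted transmetalation with 7 and reductive elimination should give the aryl pinacol boronate, the weak base KOAc neither promoting biaryl coupling nor touching the flavone or the benzyl ethers.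

Step 6
Reactants: 8 5,7,3'-tris(benzyloxy)-4'-(4,4,5,5-tetramethyl-1,3,2-dioxaborolan-2-yl)flavone
Product: 11 5,7,3'-tri-O-benzylquercetin, via 2,3-epoxyflavanone 4'-O-pinacolborate 9 (not isolated), via flavonol 4'-O-pinacolborate 10 (not isolated)
Conditions: DMDO (ca. 0.07 M in acetone, 5 equiv), CH2Cl2, 0 °C to rt; then TsOH·H2O (10 mol %), CH2Cl2, rt; H2O work-up
Reagents that add atoms: dimethyldioxirane CC1(C)OO1
Why: Proposed new method: a single electrophilic oxygen donor is asked to do two jobs that are each established on their own but have not been run together on one molecule; at ring C the dioxirane delivers oxygen in a concerted, spiro-type transfer to the C2=C3 bond, whose C3 terminus is made nucleophilic by donation from O1, and at C4' a dioxirane oxygen binds the vacant boron orbital, the aryl group shifts from boron to that oxygen as the O–O bond breaks, and acetone is released to leave the aryl pinacol borate 9. The closest known reaction types are the dimethyldioxirane epoxidation of 5,7-dialkoxyflavones with acid isomerisation to flavonols, and the ipso-hydroxylation of arylboronic pinacol esters by KHSO5 in aqueous acetone or by amine N-oxides, the latter being neutral oxygen donors that act through the same coordination and 1,2-shift sequence. No ring of the target is closed; the only ring formed is the oxirane of 9, made by one-step [2+1] oxygen transfer and reopened by TsOH at C2 via the oxocarbenium ion that O1 and ring B stabilise, after which loss of H3 gives the 3-hydroxypyranone 10 and water cleaves the O–B bond to free the 4'-phenol. The two stereocentres of 9 arise as a racemic, necessarily cis-fused pair and both return to sp2 carbon, so nothing has to be controlled. The selectivity needed is oxidation of C2=C3 and of C–B ahead of the benzylic CH2 groups and the alkoxy-rich rings A and B; the substrate secures it through its enol-ether alkene, its Lewis-acidic boron, the absence of any free hydroxyl and the borate that masks the new 4'-oxygen until work-up, with low temperature and a limited excess of oxidant as the external controls.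

Step 7
Reactants: 11 5,7,3'-tri-O-benzylquercetin
Product: 12 5,7,3'-tri-O-benzylquercetin 3,4'-bis(hydrogen sulfate)
Conditions: SO3·pyridine (8 equiv), pyridine, 60 °C; then aq. KHCO3 to pH 8; Sephadex LH-20 or C18
Reagents that add atoms: sulfur trioxide–pyridine complex [O-]S(=O)(=O)[n+]1ccccc1
Why: O-sulfonation by an amine–sulfur trioxide complex, in which the 4'-phenol and the 3-enol are the only hydroxyls of 11 so that an excess of reagent raises no regiochemical question, while the basic medium and hydrogen carbonate work-up should keep the acid-labile 3-O-sulfate as its salt.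

Step 8
Reactants: 12 5,7,3'-tri-O-benzylquercetin 3,4'-bis(hydrogen sulfate)
Product: 13 quercetin 3,4'-bis(hydrogen sulfate)
Conditions: H2 (1 atm), 10% Pd/C, KHCO3, MeOH/THF/H2O, rt; then Dowex 50W (H+ form), H2O, 0 °C, freeze-dry
Reagents that add atoms: none
Why: Catalytic hydrogenolysis should cleave the three benzylic C–O bonds while the sulfate monoester anions are inert to H2 over Pd, the tetrasubstituted C2=C3 bond of the 3-oxygenated pyranone is not reduced at 1 atm, and the KHCO3 buffer prevents acid-catalysed desulfation before the final cold proton exchange.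

**Compound list**

1 | 2',4',6'-trihydroxyacetophenone | CC(=O)c1c(O)cc(O)cc1O | starting material
2 | 2'-hydroxy-4',6'-bis(benzyloxy)acetophenone | CC(=O)c1c(O)cc(OCc2ccccc2)cc1OCc1ccccc1 | intermediate
3 | 4-bromo-3-hydroxybenzaldehyde | O=Cc1ccc(Br)c(O)c1 | starting material
4 | 3-(benzyloxy)-4-bromobenzaldehyde | O=Cc1ccc(Br)c(OCc2ccccc2)c1 | intermediate
5 | (E)-1-[2,4-bis(benzyloxy)-6-hydroxyphenyl]-3-[3-(benzyloxy)-4-bromophenyl]prop-2-en-1-one (chalcone) | O=C(/C=C/c1ccc(Br)c(OCc2ccccc2)c1)c1c(O)cc(OCc2ccccc2)cc1OCc1ccccc1 | intermediate
6 | 5,7,3'-tris(benzyloxy)-4'-bromoflavone | O=c1cc(-c2ccc(Br)c(OCc3ccccc3)c2)oc2cc(OCc3ccccc3)cc(OCc3ccccc3)c12 | intermediate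
7 | bis(pinacolato)diboron | CC1(C)OB(B2OC(C)(C)C(C)(C)O2)OC1(C)C | starting material
8 | 5,7,3'-tris(benzyloxy)-4'-(4,4,5,5-tetramethyl-1,3,2-dioxaborolan-2-yl)flavone | O=c1cc(-c2ccc(B3OC(C)(C)C(C)(C)O3)c(OCc3ccccc3)c2)oc2cc(OCc3ccccc3)cc(OCc3ccccc3)c12 | intermediate
9 | 5,7,3'-tris(benzyloxy)-2,3-epoxyflavanone 4'-O-pinacol borate (racemic, cis-fused oxirane, one enantiomer drawn) | O=C1c2c(OCc3ccccc3)cc(OCc3ccccc3)cc2O[C@@]2(c3ccc(OB4OC(C)(C)C(C)(C)O4)c(OCc4ccccc4)c3)O[C@@H]12 | intermediate (not isolated)
10 | 5,7,3'-tris(benzyloxy)-3-hydroxyflavone 4'-O-pinacol borate | O=c1c(O)c(-c2ccc(OB3OC(C)(C)C(C)(C)O3)c(OCc3ccccc3)c2)oc2cc(OCc3ccccc3)cc(OCc3ccccc3)c12 | intermediate (not isolated)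
11 | 5,7,3'-tri-O-benzylquercetin (3,4'-dihydroxy-5,7,3'-tris(benzyloxy)flavone) | O=c1c(O)c(-c2ccc(O)c(OCc3ccccc3)c2)oc2cc(OCc3ccccc3)cc(OCc3ccccc3)c12 | intermediate
12 | 5,7,3'-tri-O-benzylquercetin 3,4'-bis(hydrogen sulfate), handled as the dipotassium salt | O=c1c(OS(=O)(=O)O)c(-c2ccc(OS(=O)(=O)O)c(OCc3ccccc3)c2)oc2cc(OCc3ccccc3)cc(OCc3ccccc3)c12 | intermediate
13 | quercetin 3,4'-bis(hydrogen sulfate) (quercetin 3,4'-bissulfate) | O=c1c(OS(=O)(=O)O)c(-c2ccc(OS(=O)(=O)O)c(O)c2)oc2cc(O)cc(O)c12 | target

**Count**

Total steps: 8. Longest linear sequence: 7 steps (steps 1, 3, 4, 5, 6, 7, 8 from compound 1; the branch from compound 3 through step 2 is equally long).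

**Steps most likely to fail**

Step 6 (the proposed method). Oxygen insertion into the C–B bond by the neutral dioxirane may lag behind epoxidation. Extended exposure to the oxidant may then start C–H oxidation at the benzylic positions or hydroxylation of ring A. The fallback uses known reactions, sets out from 8 and returns at 11, and introduces the two oxygens one after the other. Ipso-hydroxylation of the boronate with NaBO3·4H2O in THF/H2O at room temperature should give 5,7,3'-tri-O-benzylluteolin F1. Acetylation with Ac2O in pyridine caps the phenol as 4'-O-acetyl-5,7,3'-tri-O-benzylluteolin F2, which also deactivates ring B. Dimethyldioxirane in acetone/CH2Cl2 at 0 °C then epoxidises only the C2=C3 bond to give the racemic cis-fused 4'-acetoxy-5,7,3'-tris(benzyloxy)-2,3-epoxyflavanone F3. Catalytic TsOH in CH2Cl2 isomerises it to 4'-O-acetyl-5,7,3'-tri-O-benzylquercetin F4. K2CO3 in MeOH/THF removes the acetate and delivers 11.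

Step 4. The hydrogen iodide formed during the iodine-mediated dehydrogenation may cleave the 5-O-benzyl ether, which is activated by the neighbouring carbonyl, and iodination of the electron-rich ring A may compete at long reaction times. The fallback sets out from 5 and returns at 6, and separates ring closure from dehydrogenation so that no HI is present. NaOAc in refluxing EtOH should close ring C by oxa-Michael addition to give racemic 5,7,3'-tris(benzyloxy)-4'-bromoflavanone F5. DDQ in 1,4-dioxane at reflux then removes the C2 and C3 hydrogens and gives 6.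

Step 7. Sulfation of the hindered 3-hydroxyl, which is hydrogen-bonded to the C4 carbonyl, may stop at the 4'-monosulfate. Partial loss of the 3-O-sulfate may also occur while the very polar salt is being purified. The fallback sets out from 11 and returns at 12, and installs both sulfates as neutral, chromatographable diesters. 2,2,2-Trichloroethyl chlorosulfate with Et3N and DMAP in THF should give 5,7,3'-tri-O-benzylquercetin 3,4'-bis(2,2,2-trichloroethyl sulfate) F6, which can be purified on silica. Zn dust and HCO2NH4 in MeOH then remove both trichloroethyl groups by reductive fragmentation to give 12 as its ammonium salt.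

**Further compounds**

F1 | step 6 | 5,7,3'-tri-O-benzylluteolin (5,7,3'-tris(benzyloxy)-4'-hydroxyflavone) | O=c1cc(-c2ccc(O)c(OCc3ccccc3)c2)oc2cc(OCc3ccccc3)cc(OCc3ccccc3)c12
F2 | step 6 | 4'-O-acetyl-5,7,3'-tri-O-benzylluteolin | O=c1cc(-c2ccc(OC(C)=O)c(OCc3ccccc3)c2)oc2cc(OCc3ccccc3)cc(OCc3ccccc3)c12
F3 | step 6 | 4'-acetoxy-5,7,3'-tris(benzyloxy)-2,3-epoxyflavanone (racemic, cis-fused oxirane, one enantiomer drawn) | O=C1c2c(OCc3ccccc3)cc(OCc3ccccc3)cc2O[C@@]2(c3ccc(OC(C)=O)c(OCc4ccccc4)c3)O[C@@H]12
F4 | step 6 | 4'-O-acetyl-5,7,3'-tri-O-benzylquercetin | O=c1c(O)c(-c2ccc(OC(C)=O)c(OCc3ccccc3)c2)oc2cc(OCc3ccccc3)cc(OCc3ccccc3)c12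
F5 | step 4 | racemic 5,7,3'-tris(benzyloxy)-4'-bromoflavanone | O=C1CC(c2ccc(Br)c(OCc3ccccc3)c2)Oc2cc(OCc3ccccc3)cc(OCc3ccccc3)c12
F6 | step 7 | 5,7,3'-tri-O-benzylquercetin 3,4'-bis(2,2,2-trichloroethyl sulfate) | O=c1c(OS(=O)(=O)OCC(Cl)(Cl)Cl)c(-c2ccc(OS(=O)(=O)OCC(Cl)(Cl)Cl)c(OCc3ccccc3)c2)oc2cc(OCc3ccccc3)cc(OCc3ccccc3)c12
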